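**Read the ends.** Take the final product of a run as the score of one competition between a chain and a side loss.

common to all: starting material 0.92 M; protic impurity 0.0184 M
- green: reagent 1.66 M; initiator 31 mM; run made earlier
- grey: reagent 1.66 M; initiator 92 mM; run made earlier
- eta: reagent 1.70 M; initiator 46 mM; time 8.0 min
- epsilon: reagent 2.50 M; initiator 46 mM; time 8.0 min

- green (time / min: starting material / %, chain carrier / %, product / %): 0.250: 84.8, 0.1, 7.6; 0.667: 65.9, 0, 19.4; 1.33: 43.4, 0, 37.3; 2.00: 26.4, 0, 51.6; 3.00: 9.7, 0, 67.3; 4.00: 3.2, 0, 74.3; 5.00: 0.5, 0.1, 76.1
- grey (time / min: starting material / %, chain carrier / %, product / %): 0.417: 69.0, 0, 22.0; 0.667: 54.5, 0.1, 33.3; 0.833: 45.9, 0, 40.5; 1.33: 25.7, 0.2, 58.4; 2.00: 9.0, 0.2, 75.1; 3.00: 1.1, 0, 82.4; 5.00: 0, 0.1, 83.1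

(readings scatter by 0.3 percentage points)

1. which of these there is most of at the end, counted by the starting material in it, eta (starting material / chain carrier / product)
2. which of these there is most of at the end, counted by the starting material in it, epsilon (starting material / chain carrier / product)
3. final amount of the leader among these, as a percentage of the starting material charged, in eta
4. final amount of the leader among these, as a percentage of the starting material charged, in epsilon

**The side number.** In the green run, product reaches 19.4% by 0.667 min and gains 18 percentage points over the equal stretch to 1.33 min, though starting material is down to 65.9% when that stretch begins. So we treat the chain's pace as steady, and we suppose that the side loss runs with the square of starting material. Let u be the fraction of starting material left, and q the side rate at the charge over the chain rate, a kind of selectivity factor. Product per starting material consumed is then the reciprocal of 1 + q·u·u. Integrated from full charge to nothing, this gives arctan(√q)/√q, which we use in the rational form (15 + 4q)/(15 + 9q). We assume that each protic impurity takes one starting material, so this share applies to the charge less 2.00%.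

**Two ways.** Counting the starting material at its last reading as product still to come, the green run's readings put 78.2% of that material into product, so its side number, read from the readings, is 1.08. The same count for the grey run gives 84.8%, and so a side number of 0.628. Their ratio, 1.72, sits on the square root of the initiator ratio, 1.72, as we expect if chain carriers end in pairs.

We also take q as inverse to reagent, since we read the steady pace as the reagent step; both earlier runs were charged with 1.66 M, so neither tests this. For eta, green then gives 0.865 and grey gives 0.867. Both lead to about 79.4% product. For epsilon, q drops to 0.588, and we commit to 83.8%.

**The forecast.** It names product as leader in both flasks, with 79% for eta (77% to 81.5%) and 86% for epsilon (79% to 94%). Its ground for epsilon: “If reagent competes with the side path, the loss shrinks by roughly the reagent ratio”. On eta it stands 0.40 points below our figure; on epsilon it stands above ours.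

**The flask.** Product leads in both, with 79.9% in eta and 83.9% in epsilon.

    starting material + initiating radical → chain carrier (k = 30000 L mol⁻¹ s⁻¹)
    starting material + protic impurity → quenched substrate (k = 5.30 L mol⁻¹ min⁻¹)
    initiator → 2 initiating radical (k = 0.00890 min⁻¹)
    2 chain carrier → ended chains B (k = 3.00 × 10⁸ L mol⁻¹ s⁻¹)
    2 starting material → homo dimer (k = 0.150 L mol⁻¹ min⁻¹)
    2 initiating radical → ended chains A (k = 9.00 × 10⁶ L mol⁻¹ s⁻¹)
    reagent + chain carrier → product + initiating radical (k = 25000 L mol⁻¹ s⁻¹)

**Where it went.** The side loss in epsilon is mainly homo dimer: with that step taken away, product stands at 97.9% instead of 83.9%. Our side number of 0.588 reckoned 83.8% for this flask. Now take the neighbour of epsilon charged with 0.55 M of starting material. Green's 1.08, scaled for initiator and reagent and then by the square of the charge, becomes 0.210, which reckons 90.6%; that flask gives 90.2%.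

(The numbers in the tables were generated by integration for substances that don't exist, noise included.)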